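**Assumptions (one line):** every stereo-labelled C=C in the target is E, the all-trans pattern of natural CoQ6. The target has no stereocentres, so "single enantiomer" is trivially satisfied. The terminal isopropylidene has no geometry.

## Retrosynthetic overview
1. No ring is built. The fully substituted benzene ring of ubiquinol-6 (**1**) comes intact from commercial 2,3-dimethoxy-5-methyl-1,4-benzoquinone (**2**), reduced to hydroquinone **3**.
2. Disconnect the aryl–CH2 bond: acid-mediated allylic C-alkylation of **3** (its only free ring carbon) with all-E-hexaprenol (**4**).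
3. Disconnect **4** at the bond between isoprene units 2 and 3: alkylation of the allylic sulfone anion of C10 unit **5** with geranylgeranyl bromide (**6**), then Pd-catalysed reductive desulfonylation and desilylation.
4. **5** comes from geraniol (**7**) by O-silylation, SeO2 hydroxylation of the terminal E-methyl, chlorination and sulfinate displacement. **6** comes from geranylgeraniol (**8**).
5. All C=C geometry is inherited from the all-E commercial terpenols, and no step touches a C=C bond.

## Route

**Step 1**
Reactants: **7** geraniol ((2E)-3,7-dimethylocta-2,6-dien-1-ol)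
Product: **9** geranyl TBS ether
Conditions: TBSCl, imidazole, DMF, 0 °C → rt
Reagents that add atoms: tert-butyldimethylsilyl chloride, CC(C)(C)[Si](C)(C)Cl
Why: O-silylation gives a protecting group that survives n-BuLi and LiBHEt3 later. No stereocentre is formed and the E-alkene is untouched.

**Step 2**
Reactants: **9**
Product: **10** (2E,6E)-8-(TBSO)-2,6-dimethylocta-2,6-dien-1-ol
Conditions: SeO2 (5 mol %), t-BuOOH, salicylic acid (cat.), CH2Cl2, 0 °C → rt; then NaBH4, EtOH, 0 °C
Reagents that add atoms: tert-butyl hydroperoxide, CC(C)(C)OO (oxygen source)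
Why: Sharpless–Umbreit SeO2 allylic oxidation (ene reaction then [2,3] shift) acts on the more electron-rich terminal trisubstituted alkene. It hydroxylates the methyl trans to the chain through a chair-like transition state, so the new C=C is E. NaBH4 reduces any over-oxidised aldehyde back to the alcohol.

**Step 3**
Reactants: **10**
Product: **11** (2E,6E)-8-chloro-3,7-dimethylocta-2,6-dienyl TBS ether
Conditions: MsCl, 2,4,6-collidine, LiCl, DMF, 0 °C
Reagents that add atoms: lithium chloride, [Li+].[Cl-] (the Cl source). MsCl and collidine leave no atoms.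
Why: the allylic mesylate forms in situ and is displaced by chloride (Meyers chlorination). This is SN2 at a primary carbon, so there is no allylic transposition and the alkene geometry is kept.

**Step 4**
Reactants: **11**
Product: **5** TBS-protected C10 allylic phenyl sulfone, tert-butyl{[(2E,6E)-3,7-dimethyl-8-(phenylsulfonyl)octa-2,6-dien-1-yl]oxy}dimethylsilane
Conditions: PhSO2Na, DMF, rt
Reagents that add atoms: sodium benzenesulfinate, [Na+].[O-]S(=O)c1ccccc1
Why: SN2 displacement by sulfinate S-attack gives the sulfone with no stereochemical change. The sulfone acidifies the CH2 (allylic, α to SO2) for the next step.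

**Step 5**
Reactants: **8** geranylgeraniol ((2E,6E,10E)-3,7,11,15-tetramethylhexadeca-2,6,10,14-tetraen-1-ol)
Product: **6** geranylgeranyl bromide
Conditions: PBr3, Et2O, 0 °C, 30 min (crude, used at once)
Reagents that add atoms: phosphorus tribromide, BrP(Br)Br
Why: SN2 conversion of a primary allylic alcohol to the bromide, with no allylic transposition and E retained.

**Step 6**
Reactants: **5** + **6**
Product: **12** branched sulfone (TBS ether; sulfone carbon racemic)
Conditions: n-BuLi, THF, −78 °C; then HMPA, **6**, −78 → −40 °C
Reagents that add atoms: none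
Why: sulfone-stabilised allylic carbanion alkylation (Biellmann-type chain extension). The anion attacks at the α-carbon by SN2 on the primary allylic bromide, forming the unit 2–unit 3 bond head-to-tail. The new sulfone-bearing stereocentre is a throwaway that is destroyed in Step 7.

**Step 7**
Reactants: **12**
Product: **13** all-E-hexaprenyl TBS ether
Conditions: Pd(dppp)Cl2 (5 mol %), LiBHEt3, THF, 0 °C → rt
Reagents that add atoms: none (only hydride is added)
Why: Pd(0) ionises the allylic sulfone to a π-allyl complex, and hydride delivery at the less hindered terminus gives the linear trisubstituted E-alkene (reductive desulfonylation). The sulfone stereocentre is lost, and the TBS ether, isolated alkenes and aryl-free chain survive.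

**Step 8**
Reactants: **13**
Product: **4** (2E,6E,10E,14E,18E)-hexaprenol
Conditions: TBAF, THF, 0 °C → rt
Reagents that add atoms: none
Why: fluoride-induced Si–O cleavage (desilylation) frees the primary allylic alcohol without touching the polyene.

**Step 9**
Reactants: **2** 2,3-dimethoxy-5-methyl-1,4-benzoquinone
Product: **3** 2,3-dimethoxy-5-methylbenzene-1,4-diol
Conditions: Na2S2O4, Et2O/H2O, rt, 15 min, under Ar
Reagents that add atoms: none (electrons from dithionite; hydrogens from water)
Why: two-electron quinone-to-hydroquinone reduction. It makes the ring electron-rich so that C6 (para to OMe, ortho to OH) is nucleophilic.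

**Step 10**
Reactants: **3** (3 equiv) + **4**
Product: **1** ubiquinol-6
Conditions: BF3·OEt2 (0.3 equiv), dry 1,4-dioxane, 40 °C, 3 h, Ar, dark; aqueous Na2S2O4 work-up
Reagents that add atoms: none (BF3 is catalytic; H2O is lost)
Why: Lewis-acid ionisation of the allylic alcohol gives a polyprenyl cation that undergoes Friedel–Crafts C-alkylation at the only free ring position, giving the 6-hexaprenyl pattern of the target. The E geometry is retained, there is no new stereocentre, and the dithionite work-up returns any air-oxidised quinone to the hydroquinone.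

## Compound list
1 | ubiquinol-6, 2,3-dimethoxy-5-methyl-6-[(all-E)-hexaprenyl]benzene-1,4-diol | COc1c(O)c(C)c(C/C=C(\C)CC/C=C(\C)CC/C=C(\C)CC/C=C(\C)CC/C=C(\C)CCC=C(C)C)c(O)c1OC | target
2 | 2,3-dimethoxy-5-methyl-1,4-benzoquinone (CoQ0) | COC1=C(OC)C(=O)C(C)=CC1=O | starting material
3 | 2,3-dimethoxy-5-methylbenzene-1,4-diol | COc1c(OC)c(O)c(C)cc1O | intermediate
4 | (2E,6E,10E,14E,18E)-3,7,11,15,19,23-hexamethyltetracosa-2,6,10,14,18,22-hexaen-1-ol (all-E-hexaprenol) | OC/C=C(\C)CC/C=C(\C)CC/C=C(\C)CC/C=C(\C)CC/C=C(\C)CCC=C(C)C | intermediate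
5 | tert-butyl{[(2E,6E)-3,7-dimethyl-8-(phenylsulfonyl)octa-2,6-dien-1-yl]oxy}dimethylsilane | CC(C)(C)[Si](C)(C)OC/C=C(\C)CC/C=C(\C)CS(=O)(=O)c1ccccc1 | intermediate
6 | geranylgeranyl bromide, (2E,6E,10E)-1-bromo-3,7,11,15-tetramethylhexadeca-2,6,10,14-tetraene | BrC/C=C(\C)CC/C=C(\C)CC/C=C(\C)CCC=C(C)C | intermediate
7 | geraniol | OC/C=C(\C)CCC=C(C)C | starting material
8 | geranylgeraniol (all-E) | OC/C=C(\C)CC/C=C(\C)CC/C=C(\C)CCC=C(C)C | starting material
9 | geranyl TBS ether | CC(C)(C)[Si](C)(C)OC/C=C(\C)CCC=C(C)C | intermediate
10 | (2E,6E)-8-[(tert-butyldimethylsilyl)oxy]-2,6-dimethylocta-2,6-dien-1-ol | CC(C)(C)[Si](C)(C)OC/C=C(\C)CC/C=C(\C)CO | intermediate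
11 | tert-butyl{[(2E,6E)-8-chloro-3,7-dimethylocta-2,6-dien-1-yl]oxy}dimethylsilane | CC(C)(C)[Si](C)(C)OC/C=C(\C)CC/C=C(\C)CCl | intermediate
12 | (2E,6E,10E,14E,18E)-1-(TBSO)-3,7,11,15,19,23-hexamethyl-8-(phenylsulfonyl)tetracosa-2,6,10,14,18,22-hexaene (C8 racemic) | CC(C)(C)[Si](C)(C)OC/C=C(\C)CC/C=C(\C)C(S(=O)(=O)c1ccccc1)C/C=C(\C)CC/C=C(\C)CC/C=C(\C)CCC=C(C)C | intermediate
13 | all-E-hexaprenyl TBS ether | CC(C)(C)[Si](C)(C)OC/C=C(\C)CC/C=C(\C)CC/C=C(\C)CC/C=C(\C)CC/C=C(\C)CCC=C(C)C | intermediate

## Summary
- Total steps: 10.
- Longest linear sequence: 8 (7 → 9 → 10 → 11 → 5 → 12 → 13 → 4 → 1, i.e. Steps 1, 2, 3, 4, 6, 7, 8, 10).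

**Three steps most likely to fail**
1. **Step 10, Friedel–Crafts coupling.** Risks are moderate yield, O-alkylation, polyene cyclisation or isomerisation, and air oxidation. Fallback: convert **4** to the bromide, then to the hexaprenyl tributylstannane with Bu3SnLi. Add this to quinone **2** with BF3·OEt2 (allylstannane addition to the quinone, then re-aromatisation) to give CoQ6, then reduce with Na2S2O4.
2. **Step 2, SeO2 hydroxylation.** Yield is modest (about 40–50 %), and over-oxidation or loss of the TBS group are possible. Fallback: obtain (2E,6E)-8-hydroxygeraniol by purchase or by biocatalytic C-H hydroxylation of geraniol (geraniol 8-hydroxylase, a P450). Then TBS-protect the C1 hydroxyl and continue from Step 3.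
3. **Step 7, Pd/LiBHEt3 desulfonylation.** Alkene migration or over-reduction of the polyene are possible. Fallback: drop the sulfone strategy and couple the allylic Grignard of **11** (Mg) with **6** under Li2CuCl4 catalysis (Cu-catalysed SN2 allyl–allyl coupling) to make **13** directly.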